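In ring B the C8=C9 alkene and C6 are separated only by the C7 methylene. With a second alkene at C5=C6, ring B becomes a skipped (1,4) cycloheptadiene in which the C1–C10 bond ties the methyl-bearing quaternary C1 to the carbinol carbon C10, which is what a vinylcarbenoid cyclopropanation followed by divinylcyclopropane rearrangement delivers. The precursor is an enantiopure ring-A cyclopentenyl diazoacetate (C1 to C6; C2 and C4 oxygens silylated), which is joined to a 1-silyloxy-3-methylbutadiene (C7 to C10): one operation forms C6–C7 and C1–C10, closes ring B and sets C1. The C6 ester then serves as a lactone tether that fixes C5 before it is degraded to the C6 oxygen.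

Key step: step 11

Remarks on the chemistry (valid for all steps)
- Target numbering is used for the ring carbons of every intermediate: ring A = C1–C5, ring B = C1, C5–C10. α is the face that carries the C1 methyl group, β the opposite face (target: 2β-OAc, 4α-OH, 4β-isopropyl, 5β-H, 6β-O-anisoyl, 10α-OH).
- Assumption: the ester alkyl group and the silyl groups are spectators; C4 is carried as a trimethylsilyl ether (small next to the carbenoid, removable beside the others) and C2 and C10 as tert-butyldimethylsilyl ethers.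
- The absolute configuration comes from (2R)-2-hydroxy-3-methylbutanoic acid, whose carbinol carbon becomes C4.
- C5 is deliberately not set by enolisation of a C6 ketone: that ketone is β,γ-unsaturated (C8=C9) and has a β-oxygen at C4, so base would move the alkene or eliminate.

Step 1
Reactants: 1 (2R)-2-hydroxy-3-methylbutanoic acid; 2 2,2-dimethylpropanal (pivalaldehyde)
Product: 3 (2R,5R)-2-tert-butyl-5-(propan-2-yl)-1,3-dioxolan-4-one
Conditions: TsOH·H2O (cat.), H2SO4 (cat.), pentane, reflux, water separator; crystallisation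
Reagents that add atoms: none
Why: Acid-catalysed acetalisation of the α-hydroxy acid (first stage of the self-regeneration of stereocentres) should give the 2,5-cis dioxolanone under thermodynamic control, the acetal centre being set by the C5 isopropyl group and the cis isomer being purified by crystallisation.

Step 2
Reactants: 3 (2R,5R)-2-tert-butyl-5-(propan-2-yl)-1,3-dioxolan-4-one; 4 tert-butyl bromoacetate
Product: 5 tert-butyl 2-[(2R,4R)-2-tert-butyl-5-oxo-4-(propan-2-yl)-1,3-dioxolan-4-yl]acetate
Conditions: LiN(iPr)2, THF, −78 °C; then 4, −78 → −30 °C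
Reagents that add atoms: none
Why: Enolate alkylation of the dioxolanone, in which the tert-butyl group on the acetal carbon sends the bromoacetate to the opposite face, so that the new C–C bond takes the place of the former C–H bond with retention and fixes the quaternary C4 (target numbering) as R.

Step 3
Reactants: 5 tert-butyl 2-[(2R,4R)-2-tert-butyl-5-oxo-4-(propan-2-yl)-1,3-dioxolan-4-yl]acetate; 6 ethyllithium
Product: 8 tert-butyl (3R)-3-hydroxy-4-oxo-3-(propan-2-yl)hexanoate, via lithium hemiketal alkoxide 7 (not isolated)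
Conditions: EtLi (1.1 equiv), THF, −78 °C; then aq. NH4Cl, → rt
Reagents that add atoms: none
Why: 1,2-Addition of an organolithium to the lactone-type carbonyl should stop at the tetrahedral lithium hemiketal at −78 °C (as in lactol formation from lactones), and aqueous work-up then releases the ethyl ketone, pivalaldehyde and the free tertiary alcohol, while the hindered tert-butyl ester and the C4 centre are untouched.

Step 4
Reactants: 8 tert-butyl (3R)-3-hydroxy-4-oxo-3-(propan-2-yl)hexanoate
Product: 9 (4R)-4-hydroxy-2-methyl-4-(propan-2-yl)cyclopentane-1,3-dione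
Conditions: KOtBu (2.2 equiv), THF, 0 °C → rt; then 1 M HCl
Reagents that add atoms: none
Why: Dieckmann-type intramolecular Claisen condensation, in which the ketone can enolise only towards its ethyl group (C1) and this enolate acylates the tert-butyl ester (C2) in a 5-exo-trig closure driven by deprotonation of the 1,3-dione, the non-enolisable C4 keeping its configuration.

Step 5
Reactants: 9 (4R)-4-hydroxy-2-methyl-4-(propan-2-yl)cyclopentane-1,3-dione
Product: 10 (5R)-5-hydroxy-3-methoxy-2-methyl-5-(propan-2-yl)cyclopent-2-en-1-one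
Conditions: Me2SO4, K2CO3, acetone, rt
Reagents that add atoms: dimethyl sulfate, COS(=O)(=O)OC
Why: O-Alkylation of the 1,3-dione enolate with a hard electrophile should occur at the oxygen on C2, remote from the fully substituted C4, which is also the more stable enol ether (no allylic strain with the C4 substituents), so that the remaining ketone is C5.

Step 6
Reactants: 10 (5R)-5-hydroxy-3-methoxy-2-methyl-5-(propan-2-yl)cyclopent-2-en-1-one; 11 methyl acetate
Product: 13 methyl 2-[(5R)-5-hydroxy-2-methyl-3-oxo-5-(propan-2-yl)cyclopent-1-en-1-yl]acetate, via tertiary carbinol adduct 12 (not isolated)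
Conditions: 11, LiN(iPr)2, THF, −78 °C; CeCl3; then 10, −78 → −30 °C; then 1 M HCl, 0 °C
Reagents that add atoms: water, O
Why: Stork–Danheiser sequence in which the cerium-modified ester enolate adds 1,2 to the only ketone (C5) and dilute acid ionises the tertiary allylic carbinol and hydrolyses the enol ether, which transposes the enone to C2=O/C1=C5 with the acetate chain on C5; lactonisation of the C4 hydroxyl is not expected because it would place the C1=C5 bond at the fusion of two five-membered rings.

Step 7
Reactants: 13 methyl 2-[(5R)-5-hydroxy-2-methyl-3-oxo-5-(propan-2-yl)cyclopent-1-en-1-yl]acetate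
Product: 14 methyl 2-[(3S,5R)-3,5-dihydroxy-2-methyl-5-(propan-2-yl)cyclopent-1-en-1-yl]acetate
Conditions: Me4NBH(OAc)3, MeCN/AcOH (1:1), −30 → 0 °C
Reagents that add atoms: none
Why: Hydroxyl-directed (Evans–Saksena) 1,2-reduction of the β-hydroxy enone, in which the C4 hydroxyl binds boron and delivers hydride to the α face of C2 (also the face opposite the isopropyl group), which sets the C2 alcohol β and trans to the C4 oxygen.

Step 8
Reactants: 14 methyl 2-[(3S,5R)-3,5-dihydroxy-2-methyl-5-(propan-2-yl)cyclopent-1-en-1-yl]acetate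
Product: 16 methyl 2-[(3S,5R)-3-[(tert-butyldimethylsilyl)oxy]-2-methyl-5-(propan-2-yl)-5-[(trimethylsilyl)oxy]cyclopent-1-en-1-yl]acetate, via mono-TBS ether 15 (not isolated)
Conditions: TBSCl, imidazole, DMF, rt; then TMSCl, rt
Reagents that add atoms: tert-butyldimethylsilyl chloride, CC(C)(C)[Si](C)(C)Cl; chlorotrimethylsilane, C[Si](C)(C)Cl
Why: Two-stage silylation in one flask, in which TBSCl/imidazole reacts only with the secondary allylic C2 hydroxyl and the smaller TMSCl then caps the hindered tertiary C4 hydroxyl.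

Step 9
Reactants: 16 methyl 2-[(3S,5R)-3-[(tert-butyldimethylsilyl)oxy]-2-methyl-5-(propan-2-yl)-5-[(trimethylsilyl)oxy]cyclopent-1-en-1-yl]acetate
Product: 17 methyl 2-diazo-2-[(3S,5R)-3-[(tert-butyldimethylsilyl)oxy]-2-methyl-5-(propan-2-yl)-5-[(trimethylsilyl)oxy]cyclopent-1-en-1-yl]acetate (fragment 1)
Conditions: p-ABSA, DBU, MeCN, 0 °C → rt
Reagents that add atoms: 4-acetamidobenzenesulfonyl azide, CC(=O)Nc1ccc(cc1)S(=O)(=O)N=[N+]=[N-]
Why: Regitz diazo transfer to the C6 methylene of the β,γ-unsaturated ester, the standard entry to vinyldiazoacetates, with silyloxy groups that are too poor as leaving groups for vinylogous elimination.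

Step 10
Reactants: 18 3-methylbut-2-enal
Product: 19 (E)-1-[(tert-butyldimethylsilyl)oxy]-3-methylbuta-1,3-diene (fragment 2)
Conditions: TBSOTf, Et3N, Et2O, 0 °C → rt; distillation
Reagents that add atoms: tert-butyldimethylsilyl trifluoromethanesulfonate, CC(C)(C)[Si](C)(C)OS(=O)(=O)C(F)(F)F
Why: Vinylogous silyl enol ether formation (O-silylation with γ-deprotonation of the enal), in which the s-trans enal should give mainly the E enol ether.

Step 11
Reactants: 17 methyl 2-diazo-2-[(3S,5R)-3-[(tert-butyldimethylsilyl)oxy]-2-methyl-5-(propan-2-yl)-5-[(trimethylsilyl)oxy]cyclopent-1-en-1-yl]acetate (fragment 1); 19 (E)-1-[(tert-butyldimethylsilyl)oxy]-3-methylbuta-1,3-diene (fragment 2)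
Product: 21 methyl ester of the hydroazulene diene (C5=C6 with the ester on C6; C8=C9; 1α-methyl; 2β-OTBS; 4α-OTMS; 4β-isopropyl; 10β-OTBS), via cis-divinylcyclopropane 20 (not isolated)
Conditions: Rh2(R-DOSP)4 (2 mol%), 19 (5 equiv), hexane, −40 °C → rt, slow addition of 17; then toluene, 90 °C
Reagents that add atoms: none
Why: The dirhodium tetraprolinate Rh2(R-DOSP)4 turns 17 into a donor/acceptor vinylcarbenoid that cyclopropanates the only accessible alkene of 19, the 1,1-disubstituted C7=C8 end (the trans enol ether alkene is inert to such bulky carbenoids and the fully substituted C1 terminus blocks vinylogous attack), with the silyloxyvinyl group cis to the cyclopentenyl donor, as 1,1-disubstituted conjugated alkenes normally add; this is the known carbenoid cyclopropanation/divinylcyclopropane Cope sequence (formal (4+3) cycloaddition of vinyldiazoacetates with dienes). Ring B is closed by the (3,3)-sigmatropic shift of 20 through a boat transition state, in which the strained C6–C8 bond breaks while C1–C10 forms, so the three-membered ring is expanded to the seven-membered ring. C1 is controlled by the catalyst: the cyclopropane expected from Rh2(R-DOSP)4 (C6→C8→C7 clockwise, seen from the face that carries both alkenyl groups) presents the β face of C5=C1 to C10 in the boat, so the methyl group ends α (the mirror-image catalyst is the alternative if the sense proves opposite). C10 is controlled by the E enol ether: the silyloxy group and C2 both lie outside the boat and end cis, so the C10 oxygen is β and trans to the C1 methyl group, to be inverted in steps 20 and 22. The step needs site selectivity for C7=C8, the cis-divinyl arrangement and catalyst control over the facial bias of 17, because the forming C1–C10 bond is syn to the C2 silyl ether; the small C4 trimethylsilyl ether, slow addition into excess 19 and final heating (the Z methyl group at C1 slows the Cope step) are chosen for this.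

Step 12
Reactants: 21 methyl ester of the hydroazulene diene
Product: 23 tricyclic butenolide (γ-lactone from O4 to the C6 carbonyl carbon; C5=C6; C8=C9; 2β-OTBS; 10β-OTBS), via C4-hydroxy ester 22 (not isolated)
Conditions: K2CO3, MeOH, rt → 40 °C
Reagents that add atoms: none
Why: Methanolysis removes only the tertiary trimethylsilyl ether (the secondary tert-butyldimethylsilyl ethers are inert), and the freed C4 oxygen, which is cis to the ester across C5=C6, closes the butenolide by intramolecular transesterification.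

Step 13
Reactants: 23 tricyclic butenolide
Product: 24 saturated cis-fused γ-lactone (5β-H; C6 unassigned)
Conditions: Mg, MeOH, 0 °C → rt; then aq. NH4Cl
Reagents that add atoms: none
Why: Electron-transfer conjugate reduction of the α,β-unsaturated lactone (Mg/MeOH) protonates C5, and because the γ-lactone that joins the α oxygen on C4 to C6 must stay cis-fused to ring A, the hydrogen is expected on the β face, which makes the ring fusion trans; the endocyclic C4–O bond lies in the nodal plane of the π system and should not be cleaved.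

Step 14
Reactants: 24 saturated cis-fused γ-lactone
Product: 25 α-hydroxy lactone (tertiary hydroxyl on C6; C6 unassigned)
Conditions: KN(SiMe3)2, THF, −78 °C; then 2-(phenylsulfonyl)-3-phenyloxaziridine, −78 °C; aq. NH4Cl
Reagents that add atoms: 2-(phenylsulfonyl)-3-phenyloxaziridine, O=S(=O)(c1ccccc1)N1OC1c1ccccc1
Why: Enolate α-hydroxylation with an N-sulfonyloxaziridine, a reagent that is inert to the C8=C9 alkene and the silyl ethers; the configuration of the new carbinol is irrelevant because C6 becomes a ketone in step 16.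

Step 15
Reactants: 25 α-hydroxy lactone
Product: 26 triol (C4–OH; C6–OH; hydroxymethyl on C6)
Conditions: LiAlH4, THF, 0 °C → rt; aq. potassium sodium tartrate
Reagents that add atoms: none
Why: Hydride reduction of the lactone to the diol gives the 1,2-diol needed for glycol cleavage and frees the C4 hydroxyl, with silyl ethers and the isolated alkene inert.

Step 16
Reactants: 26 triol
Product: 27 β-hydroxy ketone (C6 ketone; 4α-OH; 5β-H; 2β-OTBS; 10β-OTBS)
Conditions: NaIO4, THF/pH 7 buffer, 0 °C → rt
Reagents that add atoms: none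
Why: Periodate glycol cleavage (Malaprade reaction) removes the former ester carbon as formaldehyde and leaves the C6 ketone under near-neutral conditions, so that neither C5 nor the β,γ-placed C8=C9 alkene is disturbed.

Step 17
Reactants: 27 β-hydroxy ketone
Product: 28 anti-1,3-diol (4α-OH; 6β-OH)
Conditions: Me4NBH(OAc)3, MeCN/AcOH (1:1), −25 °C
Reagents that add atoms: none
Why: Hydroxyl-directed (Evans–Saksena) reduction, in which the C4 α-hydroxyl delivers hydride to the α face of C6 through a six-membered transition state and gives the 6β-alcohol (cis to H5), whereas undirected hydride would be expected to avoid the face of the α methyl group.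

Step 18
Reactants: 28 anti-1,3-diol; 29 4-methoxybenzoyl chloride
Product: 30 C6 4-methoxybenzoate (4α-OH free; 2β-OTBS; 10β-OTBS)
Conditions: Et3N, DMAP (cat.), CH2Cl2, rt
Reagents that add atoms: none
Why: DMAP-catalysed acylation of the only reactive, secondary hydroxyl (C6), the tertiary C4 hydroxyl being inert under these conditions.

Step 19
Reactants: 30 C6 4-methoxybenzoate
Product: 31 triol ester (2β-OH; 4α-OH; 10β-OH; C6 4-methoxybenzoate)
Conditions: HF·pyridine, pyridine, THF, 0 °C → rt
Reagents that add atoms: none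
Why: Fluoride cleavage of both secondary tert-butyldimethylsilyl ethers under buffered conditions that leave the ester, the tertiary alcohol and the allylic system untouched.

Step 20
Reactants: 31 triol ester
Product: 32 C10 enone (C10=O conjugated with C8=C9; 2β-OH; 4α-OH)
Conditions: MnO2, CH2Cl2, rt
Reagents that add atoms: none
Why: Chemoselective oxidation of the allylic C10 alcohol by MnO2, which leaves the saturated C2 and C4 hydroxyls and erases the wrongly configured C10 centre.

Step 21
Reactants: 32 C10 enone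
Product: 33 C2 acetate of the enone
Conditions: Ac2O, pyridine, DMAP (cat.), CH2Cl2, 0 °C → rt
Reagents that add atoms: acetic anhydride, CC(=O)OC(C)=O
Why: Acetylation of the only secondary hydroxyl left (C2), the tertiary C4 hydroxyl being unreactive; it is placed after step 20 so that the C10 alcohol cannot compete.

Step 22
Reactants: 33 C2 acetate of the enone
Product: 34 target CNP0261832.1
Conditions: NaBH4, CeCl3·7H2O, MeOH, −78 → −40 °C
Reagents that add atoms: none
Why: Luche 1,2-reduction of the enone, in which hydride should add to C10 from the β face, anti to the axial C1 methyl group on the neighbouring carbon, to give the equatorial 10α-alcohol cis to that methyl group, with the esters untouched at low temperature.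

Compound list
1 | (2R)-2-hydroxy-3-methylbutanoic acid | CC(C)[C@@H](O)C(=O)O | starting material
2 | 2,2-dimethylpropanal (pivalaldehyde) | CC(C)(C)C=O | starting material
3 | (2R,5R)-2-tert-butyl-5-(propan-2-yl)-1,3-dioxolan-4-one (2,5-cis) | CC(C)[C@H]1O[C@@H](C(C)(C)C)OC1=O | intermediate
4 | tert-butyl bromoacetate | CC(C)(C)OC(=O)CBr | starting material
5 | tert-butyl 2-[(2R,4R)-2-tert-butyl-5-oxo-4-(propan-2-yl)-1,3-dioxolan-4-yl]acetate | CC(C)[C@@]1(CC(=O)OC(C)(C)C)O[C@@H](C(C)(C)C)OC1=O | intermediate
6 | ethyllithium | [Li]CC | starting material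
7 | lithium hemiketal alkoxide from 5 and 6 (hemiketal carbon unassigned; formed in the flask, not isolated) | [Li+].CCC1([O-])O[C@H](C(C)(C)C)O[C@]1(CC(=O)OC(C)(C)C)C(C)C | intermediate
8 | tert-butyl (3R)-3-hydroxy-4-oxo-3-(propan-2-yl)hexanoate | CCC(=O)[C@](O)(C(C)C)CC(=O)OC(C)(C)C | intermediate
9 | (4R)-4-hydroxy-2-methyl-4-(propan-2-yl)cyclopentane-1,3-dione (C2 epimers and enol forms) | CC1C(=O)C[C@@](O)(C(C)C)C1=O | intermediate
10 | (5R)-5-hydroxy-3-methoxy-2-methyl-5-(propan-2-yl)cyclopent-2-en-1-one | COC1=C(C)C(=O)[C@](O)(C(C)C)C1 | intermediate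
11 | methyl acetate | COC(C)=O | starting material
12 | methyl 2-[(5R)-1,5-dihydroxy-3-methoxy-2-methyl-5-(propan-2-yl)cyclopent-2-en-1-yl]acetate (present as lithium alkoxide; C1 unassigned; not isolated) | COC(=O)CC1(O)C(C)=C(OC)C[C@@]1(O)C(C)C | intermediate
13 | methyl 2-[(5R)-5-hydroxy-2-methyl-3-oxo-5-(propan-2-yl)cyclopent-1-en-1-yl]acetate | COC(=O)CC1=C(C)C(=O)C[C@@]1(O)C(C)C | intermediate
14 | methyl 2-[(3S,5R)-3,5-dihydroxy-2-methyl-5-(propan-2-yl)cyclopent-1-en-1-yl]acetate | COC(=O)CC1=C(C)[C@@H](O)C[C@@]1(O)C(C)C | intermediate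
15 | methyl 2-[(3S,5R)-3-[(tert-butyldimethylsilyl)oxy]-5-hydroxy-2-methyl-5-(propan-2-yl)cyclopent-1-en-1-yl]acetate (not isolated) | COC(=O)CC1=C(C)[C@@H](O[Si](C)(C)C(C)(C)C)C[C@@]1(O)C(C)C | intermediate
16 | methyl 2-[(3S,5R)-3-[(tert-butyldimethylsilyl)oxy]-2-methyl-5-(propan-2-yl)-5-[(trimethylsilyl)oxy]cyclopent-1-en-1-yl]acetate | COC(=O)CC1=C(C)[C@@H](O[Si](C)(C)C(C)(C)C)C[C@@]1(O[Si](C)(C)C)C(C)C | intermediate
17 | methyl 2-diazo-2-[(3S,5R)-3-[(tert-butyldimethylsilyl)oxy]-2-methyl-5-(propan-2-yl)-5-[(trimethylsilyl)oxy]cyclopent-1-en-1-yl]acetate (fragment 1) | COC(=O)C(=[N+]=[N-])C1=C(C)[C@@H](O[Si](C)(C)C(C)(C)C)C[C@@]1(O[Si](C)(C)C)C(C)C | intermediate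
18 | 3-methylbut-2-enal | CC(C)=CC=O | starting material
19 | (E)-1-[(tert-butyldimethylsilyl)oxy]-3-methylbuta-1,3-diene (fragment 2) | C=C(C)/C=C/O[Si](C)(C)C(C)(C)C | intermediate
20 | cis-divinylcyclopropane: methyl 2-methyl-1-(ring-A cyclopentenyl)-2-[(E)-2-silyloxyethenyl]cyclopropane-1-carboxylate, the two alkenyl groups cis (not isolated) | COC(=O)[C@@]1(C2=C(C)[C@@H](O[Si](C)(C)C(C)(C)C)C[C@@]2(O[Si](C)(C)C)C(C)C)C[C@]1(C)/C=C/O[Si](C)(C)C(C)(C)C | intermediate
21 | methyl ester of the hydroazulene diene (C5=C6, ester on C6; C8=C9; 1α-Me; 2β-OTBS; 4α-OTMS; 4β-iPr; 10β-OTBS) | COC(=O)C1=C2[C@](O[Si](C)(C)C)(C(C)C)C[C@H](O[Si](C)(C)C(C)(C)C)[C@]2(C)[C@H](O[Si](C)(C)C(C)(C)C)C=C(C)C1 | intermediate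
22 | C4-hydroxy ester (21 without the trimethylsilyl group; not isolated) | COC(=O)C1=C2[C@](O)(C(C)C)C[C@H](O[Si](C)(C)C(C)(C)C)[C@]2(C)[C@H](O[Si](C)(C)C(C)(C)C)C=C(C)C1 | intermediate
23 | tricyclic butenolide (lactone O4–C(=O)–C6; C5=C6; C8=C9; 2β-OTBS; 10β-OTBS) | O=C1O[C@@]2(C(C)C)C[C@H](O[Si](C)(C)C(C)(C)C)[C@]3(C)[C@H](O[Si](C)(C)C(C)(C)C)C=C(C)CC1=C23 | intermediate
24 | saturated cis-fused γ-lactone (5β-H; C6 unassigned) | O=C1O[C@@]2(C(C)C)C[C@H](O[Si](C)(C)C(C)(C)C)[C@]3(C)[C@H](O[Si](C)(C)C(C)(C)C)C=C(C)CC1[C@@H]23 | intermediate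
25 | α-hydroxy lactone (tertiary OH on C6; C6 unassigned) | O=C1O[C@@]2(C(C)C)C[C@H](O[Si](C)(C)C(C)(C)C)[C@]3(C)[C@H](O[Si](C)(C)C(C)(C)C)C=C(C)CC1(O)[C@@H]23 | intermediate
26 | triol (4α-OH; C6 bearing OH and CH2OH, unassigned; 2β-OTBS; 10β-OTBS) | OCC2(O)CC(C)=C[C@@H](O[Si](C)(C)C(C)(C)C)[C@@]3(C)[C@@H](O[Si](C)(C)C(C)(C)C)C[C@@](O)(C(C)C)[C@H]23 | intermediate
27 | β-hydroxy ketone (C6=O; 4α-OH; 5β-H; 2β-OTBS; 10β-OTBS) | O=C2CC(C)=C[C@@H](O[Si](C)(C)C(C)(C)C)[C@@]3(C)[C@@H](O[Si](C)(C)C(C)(C)C)C[C@@](O)(C(C)C)[C@H]23 | intermediate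
28 | anti-1,3-diol (4α-OH; 6β-OH; 2β-OTBS; 10β-OTBS) | O[C@H]2CC(C)=C[C@@H](O[Si](C)(C)C(C)(C)C)[C@@]3(C)[C@@H](O[Si](C)(C)C(C)(C)C)C[C@@](O)(C(C)C)[C@H]23 | intermediate
29 | 4-methoxybenzoyl chloride | COc1ccc(cc1)C(Cl)=O | starting material
30 | C6 4-methoxybenzoate (4α-OH; 2β-OTBS; 10β-OTBS) | COc1ccc(C(=O)O[C@H]2CC(C)=C[C@@H](O[Si](C)(C)C(C)(C)C)[C@@]3(C)[C@@H](O[Si](C)(C)C(C)(C)C)C[C@@](O)(C(C)C)[C@H]23)cc1 | intermediate
31 | triol ester (2β-OH; 4α-OH; 10β-OH; C6 4-methoxybenzoate) | COc1ccc(C(=O)O[C@H]2CC(C)=C[C@@H](O)[C@@]3(C)[C@@H](O)C[C@@](O)(C(C)C)[C@H]23)cc1 | intermediate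
32 | C10 enone (2β-OH; 4α-OH; C6 4-methoxybenzoate) | COc1ccc(C(=O)O[C@H]2CC(C)=CC(=O)[C@@]3(C)[C@@H](O)C[C@@](O)(C(C)C)[C@H]23)cc1 | intermediate
33 | C2 acetate of the enone | COc1ccc(C(=O)O[C@H]2CC(C)=CC(=O)[C@@]3(C)[C@@H](OC(C)=O)C[C@@](O)(C(C)C)[C@H]23)cc1 | intermediate
34 | CNP0261832.1 (2β-acetoxy; 4α-hydroxy; 4β-isopropyl; 5β-H; 6β-(4-methoxybenzoyloxy); 10α-hydroxy; C8=C9) | COc1ccc(C(=O)O[C@H]2CC(C)=C[C@H](O)[C@@]3(C)[C@@H](OC(C)=O)C[C@@](O)(C(C)C)[C@H]23)cc1 | target

Total step count: 22. Longest linear sequence: 21 steps (steps 1 to 9, then 11 to 22; step 10 makes fragment 2).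

Steps most likely to fail

1. Step 11 (key step). The carbenoid is flanked by the C1 methyl group and the fully substituted C4, so cyclopropanation may be too slow and be overtaken by carbene dimerisation or insertion. The cyclopropanation may also follow the facial bias of 17 and not that of the catalyst, or place the methyl group instead of the silyloxyvinyl group cis to the cyclopentenyl ring. Finally the Cope step may stall, because the forming C1–C10 bond is syn to the C2 silyl ether and eclipses the C10 silyloxy group. Fallback (C2 stereocentre set after ring B): it sets out from 13. Silylation with N-(trimethylsilyl)imidazole gives the trimethylsilyl ether of the keto ester F1, and diazo transfer (p-ABSA, Et3N, MeCN) gives the diazo enone F2. The same rhodium-catalysed reaction with 19 then runs through the divinylcyclopropane F3 to the bicyclic C2 ketone F4, whose flat C2 no longer opposes the boat transition state. Reduction with NaBH4/CeCl3·7H2O (hydride from the α face, since the β face is screened by the isopropyl and C10 silyloxy groups) gives the 2β-alcohol F5, and TBSOTf/2,6-lutidine brings the route back to 21.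

2. Step 13. Electron transfer to the butenolide may lead to fission of the allylic C4–O bond, or the fully substituted alkene may not be reduced at all. Fallback (Curtius degradation instead of the lactone tether): it sets out from 21. Dealkylative cleavage of the methyl ester (n-PrSLi, HMPA) gives the acid F6. DPPA/Et3N gives the acyl azide F7, which on heating in toluene rearranges to the vinyl isocyanate F8 and is trapped with methanol as the enecarbamate F9. Aqueous oxalic acid in THF hydrolyses the carbamate and the trimethylsilyl ether to the C6 ketone, expected first as the cis-fused C5 epimer F10 (protonation from the open α face). Brief contact with DBU equilibrates it to the trans-fused ketone 27, where the route is rejoined. This path risks migration of the C8=C9 alkene and is therefore only the reserve.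

3. Step 6. The ester enolate may act as a base (deprotonation of the vinylogous ester at C3), or fail to add to a ketone that is screened by the fully substituted C4 and deactivated by the enol ether. Fallback (more reactive allyl nucleophile, oxidation level adjusted afterwards): it sets out from 10. CH2=CHCH2MgBr/CeCl3 followed by 1 M HCl gives, through the carbinol F11, the allyl enone F12. Ozonolysis of the terminal alkene (O3, CH2Cl2/MeOH, −78 °C, then Me2S; the electron-poor ring alkene is spared) gives the aldehyde F13. NaClO2 oxidation (Pinnick) gives the acid F14, and TMSCHN2 brings the route back to 13.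

Further compounds
F1 | step 11 | methyl 2-[(5R)-2-methyl-3-oxo-5-(propan-2-yl)-5-[(trimethylsilyl)oxy]cyclopent-1-en-1-yl]acetate | COC(=O)CC1=C(C)C(=O)C[C@@]1(O[Si](C)(C)C)C(C)C
F2 | step 11 | methyl 2-diazo-2-[(5R)-2-methyl-3-oxo-5-(propan-2-yl)-5-[(trimethylsilyl)oxy]cyclopent-1-en-1-yl]acetate | COC(=O)C(=[N+]=[N-])C1=C(C)C(=O)C[C@@]1(O[Si](C)(C)C)C(C)C
F3 | step 11 | cis-divinylcyclopropane from F2 and 19 (C2 ketone analogue of 20) | COC(=O)[C@@]1(C2=C(C)C(=O)C[C@@]2(O[Si](C)(C)C)C(C)C)C[C@]1(C)/C=C/O[Si](C)(C)C(C)(C)C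
F4 | step 11 | bicyclic C2 ketone (analogue of 21 with C2=O) | COC(=O)C1=C2[C@](O[Si](C)(C)C)(C(C)C)CC(=O)[C@]2(C)[C@H](O[Si](C)(C)C(C)(C)C)C=C(C)C1
F5 | step 11 | 2β-alcohol (21 without the C2 silyl group) | COC(=O)C1=C2[C@](O[Si](C)(C)C)(C(C)C)C[C@H](O)[C@]2(C)[C@H](O[Si](C)(C)C(C)(C)C)C=C(C)C1
F6 | step 13 | carboxylic acid of 21 | OC(=O)C1=C2[C@](O[Si](C)(C)C)(C(C)C)C[C@H](O[Si](C)(C)C(C)(C)C)[C@]2(C)[C@H](O[Si](C)(C)C(C)(C)C)C=C(C)C1
F7 | step 13 | acyl azide of F6 | [N-]=[N+]=NC(=O)C1=C2[C@](O[Si](C)(C)C)(C(C)C)C[C@H](O[Si](C)(C)C(C)(C)C)[C@]2(C)[C@H](O[Si](C)(C)C(C)(C)C)C=C(C)C1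
F8 | step 13 | C6 vinyl isocyanate | O=C=NC1=C2[C@](O[Si](C)(C)C)(C(C)C)C[C@H](O[Si](C)(C)C(C)(C)C)[C@]2(C)[C@H](O[Si](C)(C)C(C)(C)C)C=C(C)C1
F9 | step 13 | methyl N-vinylcarbamate (enecarbamate at C6) | COC(=O)NC1=C2[C@](O[Si](C)(C)C)(C(C)C)C[C@H](O[Si](C)(C)C(C)(C)C)[C@]2(C)[C@H](O[Si](C)(C)C(C)(C)C)C=C(C)C1
F10 | step 13 | C5 epimer of 27 (cis-fused, 5α-H) | O=C2CC(C)=C[C@@H](O[Si](C)(C)C(C)(C)C)[C@@]3(C)[C@@H](O[Si](C)(C)C(C)(C)C)C[C@@](O)(C(C)C)[C@@H]23
F11 | step 6 | (5R)-3-methoxy-2-methyl-5-(propan-2-yl)-1-(prop-2-en-1-yl)cyclopent-2-ene-1,5-diol (C1 unassigned) | C=CCC1(O)C(C)=C(OC)C[C@@]1(O)C(C)C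
F12 | step 6 | (4R)-4-hydroxy-2-methyl-4-(propan-2-yl)-3-(prop-2-en-1-yl)cyclopent-2-en-1-one | C=CCC1=C(C)C(=O)C[C@@]1(O)C(C)C
F13 | step 6 | 2-[(5R)-5-hydroxy-2-methyl-3-oxo-5-(propan-2-yl)cyclopent-1-en-1-yl]acetaldehyde | O=CCC1=C(C)C(=O)C[C@@]1(O)C(C)C
F14 | step 6 | 2-[(5R)-5-hydroxy-2-methyl-3-oxo-5-(propan-2-yl)cyclopent-1-en-1-yl]acetic acid | OC(=O)CC1=C(C)C(=O)C[C@@]1(O)C(C)C
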